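**Remarks (assumptions)**

- The SMILES is read as (6R,6'R)-ε,ε-carotene, C40H56, C2-symmetric, with all nine chain double bonds E. Carotenoid numbering is used: ring C1 (gem-dimethyl) to C6 (chain-bearing), chain C7 to C15, primes for the second half.
- Crystalline all-E-β,β-carotene 1 is taken as the commercial starting material; canthaxanthin 2 is also sold, so step 1 may be replaced by purchase.

## The problem

The target is an all-E nonaene chain (C7 to C7', four methyl branches) ending on both sides in a 2,6,6-trimethylcyclohex-2-enyl (ε) ring. It has no heteroatom and only two stereocentres, C6 and C6'. Each is a bis-allylic methine between the quaternary C1, the ring double bond C4=C5 and the chain double bond C7=C8. It is therefore hard to reach by intermolecular C–C bond formation and easy to lose: base (deprotonation at C6) or acid moves C4=C5 to C5=C6, giving the conjugated, achiral β-ring, which is downhill. The two centres are eighteen bonds apart and cannot control each other, so each needs an external source of chirality, and every lapse appears as the meso (6R,6'S) diastereomer. The chain is sensitive to light, oxygen, acid, radicals and electrophiles, but its construction is a solved problem: the fully conjugated isomer, β,β-carotene 1, is a bulk chemical. What remains is the contra-thermodynamic placement of the two ring double bonds together with the absolute configuration at C6 and C6', done late, near neutrality, and leaving no functional group behind.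

The enabling feature is the three-atom unit C4=C5(CH3)–C6(H) in each ring. A ring double bond with a hydrogen-bearing stereocentre at its allylic position is the retron of a suprafacial reductive 1,3-transposition: retro-ene loss of N2 from an allylic diazene on C4 of a β-ring (C5=C6). The unit occurs in both rings of a C2-symmetric molecule, so the operation can be run at both ends at once on an achiral, fully conjugated C40 precursor oxygenated at C4 and C4'.

## Retrosynthesis

**7 ⇒ 6.** The C6–H and C6'–H bonds are cut, not a carbon–carbon bond. Each hydrogen is traced back to the N–H of an allylic diazene on C4 of a β-ring, and the double bonds return from C4=C5 to C5=C6. The neighbouring cuts (C6–C7, or any chain double bond) leave the labile stereocentre inside a building block that must be made enantiopure and carried through every chain-forming step; this cut removes the stereocentre itself. The precursor, bis-diazene 6, has the fully conjugated β,β-skeleton, and its only stereocentres are two C–N carbons. The forward reaction must deliver hydrogen to C6 only, on one face, and faster than any other way of losing N2.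

**6 ⇒ 5 ⇒ 4.** The C4–N and C4'–N bonds are cut. A diazene cannot be stored, so 6 is generated from the bis(N-sulfonylhydrazine) 5 by loss of sulfinic acid, and 5 from the (4S,4'S)-diol 4 by a twofold Mitsunobu displacement with a sulfonylhydrazide. Displacement with inversion is preferred to a hydrazone reduction because it ties C4 (and hence C6) to a carbinol centre, the easiest kind of stereocentre to set. Diol 4 is much simpler than 7 in the sense that matters: it has the thermodynamically preferred skeleton and is two steps from a commodity. The forward reaction must go by displacement, not ionisation, at a carbon allylic to an undecaene.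

**4 ⇒ 3 ⇒ 2.** The C4–H and C4'–H bonds are cut: 4 is the product of a twofold enantioselective 1,2-reduction of canthaxanthin 2, through borate ester 3 and its hydrolysis. Catalytic asymmetric ketone reduction is chosen over resolution or a chiral building block because 2 is achiral and symmetric, so all stereochemical information enters from one catalyst in two independent events. Most of the error is channelled into the separable meso diol. The forward reaction must be 1,2-selective and leave the polyene untouched.

**2 ⇒ 1.** The two C4=O oxygens are removed: 2 arises by allylic oxidation of the ring methylenes C4 and C4' of 1, the only CH2 groups allylic to the polyene. Building 2 by chain assembly from C15 and C10 pieces would cost many steps for a skeleton that 1 already has. The oxygens are traceless handles: introduced in step 1, used to set configuration in step 2, expelled in step 3. Overall the plan is an enantioselective, contra-thermodynamic isomerisation of 1 to 7 in three steps.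

## Roads not taken

**Alternative 1:** (the obvious route) Cut the C11=C12 and C11'=C12' double bonds. The forward key step is a twofold Wittig reaction of the C15 phosphonium salt A2, made from (R)-α-ionone A1, with the C10 dialdehyde A3 (C15 + C10 + C15).
- It only assembles a chain that is already available in bulk and leaves the real problem untouched.
- A1 must be obtained enantiopure by resolution or a multistep asymmetric synthesis.
- The C6–H of A1 is the γ-hydrogen of an enone, so base causes racemisation and drift to the β-isomer.
- The stereocentre must then survive acid-mediated phosphonium salt formation through an allylic cation and two ylide steps.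
- The Wittig steps give 11Z isomers that need isomerisation.
- The chosen plan creates both stereocentres in the last step, needs no chiral building block and is at most half as long.

**Alternative 2:** Cut the central C15=C15' double bond. The forward key step is reductive dimerisation (McMurry coupling with low-valent titanium) of two molecules of (R)-α-retinal A4, a tail-to-tail C20 + C20 union that echoes the biosynthetic origin of the C40 skeleton.
- It uses the C2 symmetry well, but A4 must be built linearly from A1 by two chain-extension cycles, so every objection to an enantiopure ε-building block remains and is carried over more steps.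
- The Lewis-acidic titanium medium endangers the position of the ε-ring double bond.
- The new central double bond forms as an E/Z mixture.

**Alternative 3:** Cut the C1–C6 and C1'–C6' ring bonds. The forward key step is a twofold proton-initiated cyclisation of lycopene A5 with a chiral Brønsted acid, the direct copy of the biosynthetic ε-cyclase step. It would form both rings and both stereocentres from an achiral C40 polyene at once.
- Without the enzyme, the undecaene of A5 is far more basic than the two isolated C1=C2 bonds that must be protonated.
- The C5 cation left after ring closure can lose a proton from C4, C6 or C18 and prefers the conjugated (β) outcome.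
- No chiral acid is known to control two remote termini of a polyene.
- The chosen plan keeps the idea of editing an achiral C40 carotenoid at both ends but replaces the cationic step by a concerted hydrogen transfer whose site and face are fixed by a six-membered transition state.

Key step: step 3

## Route

All operations are to be run under argon in subdued light; silica is deactivated with triethylamine.

**Step 1**
Reactants: 1 all-E-β,β-carotene
Product: 2 canthaxanthin (all-E-β,β-carotene-4,4'-dione)
Conditions: NaClO3 (aq.), cat. I2, CHCl3/H2O, 20–25 °C
Reagents that add atoms: water, O (carbonyl oxygen, by hydrolysis at C4); sodium chlorate, [Na+].[O-]Cl(=O)=O (terminal oxidant and possible oxygen donor)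
Why: Iodine-mediated allylic oxidation, the industrial reaction type for this very substrate: C4 and C4' are the only methylene groups allylic to the undecaene, so they are functionalised selectively, the C–I or C–OH stage is oxidised on to the ketone, and chlorate re-oxidises iodide. No stereocentre is formed.

**Step 2**
Reactants: 2 canthaxanthin
Product: 4 (4S,4'S)-β,β-carotene-4,4'-diol, via bis-catecholborate ester 3 (not isolated)
Conditions: (R)-1-methyl-3,3-diphenyltetrahydro-1H,3H-pyrrolo[1,2-c][1,3,2]oxazaborole ((R)-Me-CBS, cat.), catecholborane, CH2Cl2/toluene, −60 to −40 °C; MeOH, then aq. NaOH wash
Reagents that add atoms: none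
Why: Corey–Bakshi–Shibata reduction: each C4 carbonyl lies between the small C3 methylene and the large, fully substituted alkenyl carbon C5, so by the standard model the (R)-catalyst should give the S carbinol (the sense is to be confirmed on 4 by Mosher ester analysis and the (S)-catalyst used if it is reversed). Catecholborane at low temperature should give 1,2-reduction only, and the two remote carbonyls react independently, so residual error ends mostly in the meso diol, which chromatography and crystallisation should remove.

**Step 3**
Reactants: 4 (4S,4'S)-β,β-carotene-4,4'-diol
Product: 7 (6R,6'R)-ε,ε-carotene, via bis-sulfonylhydrazine 5 (not isolated), via bis-diazene 6 (not isolated)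
Conditions: PPh3, DEAD, N-methylmorpholine/THF, −30 °C; add 4, then NBSH (2-nitrobenzenesulfonylhydrazide, near stoichiometric); −30 °C → 23 °C; crystallisation (CH2Cl2/MeOH)
Reagents that add atoms: none
Why: Allylic diazene rearrangement (reductive 1,3-transposition of an allylic alcohol by Mitsunobu displacement with NBSH), run twice in one flask: the preformed PPh3/DEAD betaine turns each C4 hydroxyl into an oxyphosphonium leaving group, the sulfonamide nitrogen of NBSH displaces it with inversion to give 5, and above about −15 °C 5 loses 2-nitrobenzenesulfinic acid to give the monoalkyl diazene 6. In 6 the N=N–H unit, held pseudoaxially on C4, passes its hydrogen to C6 through a six-membered retro-ene transition state while N2 leaves and the double bond moves from C5=C6 to C4=C5; the closest known cases are reductive transpositions of cyclohexenols and of enone tosylhydrazones that place a ring-fusion hydrogen on a fully substituted carbon next to a quaternary centre, as C6 is next to C1. No ring is closed. The new stereocentres C6 and C6' are controlled only by the C4 and C4' carbinol centres of 4: inversion puts nitrogen on the face opposite the former hydroxyl and hydrogen is delivered suprafacially on the nitrogen face, so 4S gives 6R at each end, independently, and a lapse at one end would give the separable meso isomer. Three selectivities are needed: displacement and not ionisation at C4, secured by −30 °C, a weakly basic and poorly ionising medium and formation of the betaine before the diol is added; hydrogen transfer to C6 and not further down the chain, enforced by the cyclic transition state because the E-configured C7=C8 bond keeps C8 out of reach of the N–H; and concerted loss of N2 in preference to a radical path, which the intramolecular process should win at or below room temperature. Loss of N2 pays for taking two double bonds out of conjugation, which no equilibrium method could do, and NBSH contributes only the two hydrogens at C6 and C6'. N-Methylmorpholine buffers the sulfinic acid, so neither the acid-labile diol nor the bis-allylic C6–H of the product meets acid, and NBSH is kept near stoichiometric so that little diimide can form on warming.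

## Compound list

1 | all-E-β,β-carotene | CC1=C(C(C)(C)CCC1)/C=C/C(C)=C/C=C/C(C)=C/C=C/C=C(C)/C=C/C=C(C)/C=C/C1=C(C)CCCC1(C)C | starting material
2 | canthaxanthin (all-E-β,β-carotene-4,4'-dione) | CC1=C(C(C)(C)CCC1=O)/C=C/C(C)=C/C=C/C(C)=C/C=C/C=C(C)/C=C/C=C(C)/C=C/C1=C(C)C(=O)CCC1(C)C | intermediate
3 | (4S,4'S)-4,4'-bis(1,3,2-benzodioxaborol-2-yloxy)-β,β-carotene (not isolated) | CC1=C(C(C)(C)CC[C@@H]1OB2Oc3ccccc3O2)/C=C/C(C)=C/C=C/C(C)=C/C=C/C=C(C)/C=C/C=C(C)/C=C/C1=C(C)[C@@H](OB2Oc3ccccc3O2)CCC1(C)C | intermediate
4 | (4S,4'S)-β,β-carotene-4,4'-diol ((4S,4'S)-isozeaxanthin) | CC1=C(C(C)(C)CC[C@@H]1O)/C=C/C(C)=C/C=C/C(C)=C/C=C/C=C(C)/C=C/C=C(C)/C=C/C1=C(C)[C@@H](O)CCC1(C)C | intermediate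
5 | (4R,4'R)-4,4'-bis[1-(2-nitrobenzenesulfonyl)hydrazin-1-yl]-β,β-carotene (not isolated) | CC1=C(C(C)(C)CC[C@H]1N(N)S(=O)(=O)c2ccccc2[N+](=O)[O-])/C=C/C(C)=C/C=C/C(C)=C/C=C/C=C(C)/C=C/C=C(C)/C=C/C1=C(C)[C@H](N(N)S(=O)(=O)c2ccccc2[N+](=O)[O-])CCC1(C)C | intermediate
6 | (4R,4'R)-4,4'-bis(diazenyl)-β,β-carotene (not isolated) | CC1=C(C(C)(C)CC[C@H]1N=N)/C=C/C(C)=C/C=C/C(C)=C/C=C/C=C(C)/C=C/C=C(C)/C=C/C1=C(C)[C@H](N=N)CCC1(C)C | intermediate
7 | (6R,6'R)-ε,ε-carotene | CC1=CCCC(C)(C)[C@H]1/C=C/C(C)=C/C=C/C(C)=C/C=C/C=C(C)/C=C/C=C(C)/C=C/[C@H]1C(C)=CCCC1(C)C | target

## Step count and risks

Total step count: 3. Longest linear sequence: 3 steps (1 → 2 → 4 → 7).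

**Step 3 (key step).**
- Most likely failure: ionisation of the C4 oxyphosphonium group to a polyenyl cation before the sulfonylhydrazide can displace it, because the carbon is allylic to eleven conjugated double bonds. This would erode the stereochemical fidelity at C4 and hence at C6, and would open elimination towards C3.
- Further risks: loss of N2 by a non-concerted path, which would reduce without transposition, and diimide from surplus NBSH saturating chain double bonds.
- Fallback (sets out from 4, returns at 7): formylation of 4 with formic acetic anhydride and pyridine at 0 °C would give (4S,4'S)-4,4'-bis(formyloxy)-β,β-carotene F1. Catalytic Pd(OAc)2 with n-Bu3P (one phosphine per palladium) in THF would generate zerovalent palladium, which adds to each allylic formate with inversion. After loss of CO2 the palladium hydride should pass hydrogen to the more substituted allyl terminus C6 on its own face, again anti to the former oxygen. The same 7 results by an organometallic hydride transfer in place of the pericyclic one, and with a much poorer leaving group on C4.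

**Step 2.**
- Most likely failure: insufficient facial discrimination at one or both carbonyl groups, or incomplete reduction because 2 is sparingly soluble at low temperature; conjugate reduction or hydroboration of the chain is a lesser risk.
- Fallback (sets out from 2, returns at 4): NaBH4 in THF/MeOH at 0 °C would give β,β-carotene-4,4'-diol as the mixture of (4R,4'R), (4S,4'S) and meso forms F2. A lipase (Pseudomonas cepacia lipase or Candida antarctica lipase B) with vinyl acetate in toluene should acetylate the (4R)-configured carbinol ends, as the usual empirical rule for lipases and secondary alcohols predicts with the C5 side as the large group. The (4R,4'R)-diol would become (4R,4'R)-4,4'-diacetoxy-β,β-carotene F3 and the meso diol would become (4R,4'S)-4-acetoxy-β,β-caroten-4'-ol F4. Diol 4 is then the only unacylated diol and is separated by chromatography. This replaces asymmetric catalysis by kinetic resolution.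

**Step 1.**
- Most likely failure: over-oxidation or cleavage of the chain, stopping at the mono-oxidised stage, and iodine-induced E/Z isomerisation, because the oxidant is not specific for the ring methylenes.
- Fallback (sets out from 1, returns at 2): NBS in CHCl3/AcOH at −15 °C followed by an amine base would give 4,4'-diacetoxy-β,β-carotene (mixture of stereoisomers) F5 by allylic bromination and acetolysis. K2CO3 in MeOH would release the stereorandom 4,4'-diol F2, and MnO2 in CH2Cl2 would oxidise both allylic carbinols to 2. This is a stepwise substitution–oxidation sequence in place of the direct oxidation.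

## Further compounds

F1 | step 3 | (4S,4'S)-4,4'-bis(formyloxy)-β,β-carotene | CC1=C(C(C)(C)CC[C@@H]1OC=O)/C=C/C(C)=C/C=C/C(C)=C/C=C/C=C(C)/C=C/C=C(C)/C=C/C1=C(C)[C@@H](OC=O)CCC1(C)C
F2 | step 2 | β,β-carotene-4,4'-diol, mixture of (4R,4'R), (4S,4'S) and meso forms | CC1=C(C(C)(C)CCC1O)/C=C/C(C)=C/C=C/C(C)=C/C=C/C=C(C)/C=C/C=C(C)/C=C/C1=C(C)C(O)CCC1(C)C
F3 | step 2 | (4R,4'R)-4,4'-diacetoxy-β,β-carotene | CC1=C(C(C)(C)CC[C@H]1OC(C)=O)/C=C/C(C)=C/C=C/C(C)=C/C=C/C=C(C)/C=C/C=C(C)/C=C/C1=C(C)[C@H](OC(C)=O)CCC1(C)C
F4 | step 2 | (4R,4'S)-4-acetoxy-β,β-caroten-4'-ol | CC1=C(C(C)(C)CC[C@H]1OC(C)=O)/C=C/C(C)=C/C=C/C(C)=C/C=C/C=C(C)/C=C/C=C(C)/C=C/C1=C(C)[C@@H](O)CCC1(C)C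
F5 | step 1 | 4,4'-diacetoxy-β,β-carotene, mixture of stereoisomers at C4 and C4' | CC1=C(C(C)(C)CCC1OC(C)=O)/C=C/C(C)=C/C=C/C(C)=C/C=C/C=C(C)/C=C/C=C(C)/C=C/C1=C(C)C(OC(C)=O)CCC1(C)C
A1 | alternative 1 | (R)-α-ionone | CC(=O)/C=C/[C@H]1C(C)=CCCC1(C)C
A2 | alternative 1 | [(2E,4E)-3-methyl-5-[(1R)-2,6,6-trimethylcyclohex-2-en-1-yl]penta-2,4-dien-1-yl]triphenylphosphonium bromide | CC1=CCCC(C)(C)[C@H]1/C=C/C(C)=C/C[P+](c1ccccc1)(c1ccccc1)c1ccccc1.[Br-]
A3 | alternative 1 | (2E,4E,6E)-2,7-dimethylocta-2,4,6-trienedial | O=C/C(C)=C/C=C/C=C(C)/C=O
A4 | alternative 2 | (R)-α-retinal | CC1=CCCC(C)(C)[C@H]1/C=C/C(C)=C/C=C/C(C)=C/C=O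
A5 | alternative 3 | all-E-lycopene | CC(C)=CCC/C(C)=C/C=C/C(C)=C/C=C/C(C)=C/C=C/C=C(C)/C=C/C=C(C)/C=C/C=C(C)/CCC=C(C)C
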